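**Retrosynthetic overview**
1. Target 19 comes from its TBS ether 18 by desilylation. The only ring is the cyclohexenone ring A (C1 = ketone carbon next to the carbinol carbon C6, C2 = acyl-bearing carbon, C3 = enol carbon, C1′ = exocyclic acyl carbon), and it is made in step 8.
2. 18 comes from the acyclic ynone acid 15 by a base/DMAP-triggered isomerisation: carboxylate oxa-Michael addition gives a transient enol δ-lactone ring, then an O-to-C acyl shift forms the C1–C2 bond and closes ring A.
3. Enabling feature: in 15 the C2≡C3 triple bond of the ynone is the dehydrated form of the C1′–C2–C3 β-diketone and is placed so that the C1 carboxyl oxygen reaches C3 through a six-membered ring. The resulting vinylogous anhydride holds the C1 acyl group 1,3 to the nucleophilic C2, so the alkyne both activates the acid and unmasks the carbon nucleophile.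
4. 15 comes from the acetylide of (R)-2-silyloxyhex-5-ynoic acid 12 and Weinreb amide 8 (C2–C1′ bond). The C6 stereocentre comes from (R)-2-aminohex-5-ynoic acid 9 by retentive diazotisation.
5. 8 comes from Suzuki–Miyaura coupling of alkenylboronate 4 (from oct-7-ynoic acid 1) with (E)-1-iododec-1-ene 7 (from dec-1-yne 5), which fixes the (7E,9E)-diene.

Key step: step 8

Assumption: the target is treated as the drawn enol tautomer of a rapidly equilibrating β-triketone (tautomers are not distinguished), and (R)-2-aminohex-5-ynoic acid is taken as a purchasable amino acid.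

**Route**

Step 1
Reactants: 1 oct-7-ynoic acid
Product: 3 N-methoxy-N-methyloct-7-ynamide, via acyl imidazole 2 (not isolated)
Conditions: CDI, CH2Cl2, rt; then MeNH(OMe)·HCl, rt
Reagents that add atoms: N,O-dimethylhydroxylamine hydrochloride, CNOC.Cl
Why: CDI converts the acid into the acyl imidazole 2, which is aminolysed by N,O-dimethylhydroxylamine in a standard Weinreb amide synthesis that should leave the terminal alkyne untouched.

Step 2
Reactants: 3 N-methoxy-N-methyloct-7-ynamide
Product: 4 (E)-N-methoxy-N-methyl-8-(4,4,5,5-tetramethyl-1,3,2-dioxaborolan-2-yl)oct-7-enamide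
Conditions: HBpin (1.2 equiv), Cy2BH (5 mol%), THF, rt
Reagents that add atoms: pinacolborane, CC1(C)OBOC1(C)C
Why: Dialkylborane-catalysed syn-hydroboration of the terminal alkyne with pinacolborane should place boron at the terminal carbon and give the (E)-alkenylboronate, the tertiary amide being inert to HBpin at room temperature.

Step 3
Reactants: 5 dec-1-yne
Product: 7 (E)-1-iododec-1-ene, via alkenylzirconocene chloride 6 (not isolated)
Conditions: Cp2Zr(H)Cl (1.1 equiv), CH2Cl2, rt; then I2, 0 °C
Reagents that add atoms: iodine, [I][I]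
Why: Syn-hydrozirconation of the terminal alkyne places zirconium at the terminus, and iodinolysis of the C–Zr bond with retention should give the (E)-iodoalkene.

Step 4
Reactants: 4 (E)-N-methoxy-N-methyl-8-(4,4,5,5-tetramethyl-1,3,2-dioxaborolan-2-yl)oct-7-enamide; 7 (E)-1-iododec-1-ene
Product: 8 (7E,9E)-N-methoxy-N-methyloctadeca-7,9-dienamide
Conditions: Pd(PPh3)4 (5 mol%), 2 M aq. NaOH, THF, 50 °C
Reagents that add atoms: none
Why: The Suzuki–Miyaura coupling proceeds with retention at both sp2 carbons, so the (7E,9E)-diene should follow directly from the two syn-hydrometalations, and the amide tolerates the aqueous base.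

Step 5
Reactants: 9 (R)-2-aminohex-5-ynoic acid
Product: 10 (R)-2-hydroxyhex-5-ynoic acid
Conditions: NaNO2, 1 M aq. H2SO4, 0 °C to rt
Reagents that add atoms: water, O
Why: Nitrous acid deamination of an α-amino acid should replace NH2 by OH with net retention (double inversion through participation of the neighbouring carboxylate), so the (R)-centre that becomes C6 of the target is taken from the chiral pool.

Step 6
Reactants: 10 (R)-2-hydroxyhex-5-ynoic acid
Product: 12 (R)-2-[(tert-butyldimethylsilyl)oxy]hex-5-ynoic acid, via bis-silyl compound 11 (not isolated)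
Conditions: TBSCl (2.5 equiv), imidazole, DMF, rt; then K2CO3, THF/H2O, rt; acidify to pH 4
Reagents that add atoms: tert-butyldimethylsilyl chloride, CC(C)(C)[Si](C)(C)Cl
Why: Exhaustive silylation gives the silyl ether silyl ester 11, whose far more labile silyl ester should be hydrolysed selectively by aqueous carbonate to leave the TBS ether acid (the ether is needed so that only the carboxylate can add to the ynone in step 8).

Step 7
Reactants: 12 (R)-2-[(tert-butyldimethylsilyl)oxy]hex-5-ynoic acid; 8 (7E,9E)-N-methoxy-N-methyloctadeca-7,9-dienamide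
Product: 15 (2R,13E,15E)-2-[(tert-butyldimethylsilyl)oxy]-7-oxotetracosa-13,15-dien-5-ynoic acid, via dilithio acetylide carboxylate 13 (not isolated), via tetrahedral lithium adduct 14 (not isolated)
Conditions: n-BuLi (2.1 equiv), THF, −78 °C; then 8, −78 to 0 °C; cold 1 M HCl quench
Reagents that add atoms: none
Why: In this Weinreb ketone synthesis the acetylide carbon of dianion 13 should add once to the amide to give the chelated tetrahedral adduct 14, which collapses to the ynone only on the acidic quench (the released amine is protonated and cannot add to the ynone), while the carboxylate α-C–H is not removed by n-BuLi at −78 °C so the stereocentre is kept.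

Step 8
Reactants: 15 (2R,13E,15E)-2-[(tert-butyldimethylsilyl)oxy]-7-oxotetracosa-13,15-dien-5-ynoic acid
Product: 18 (6R)-6-[(tert-butyldimethylsilyl)oxy]-3-hydroxy-2-[(7E,9E)-octadeca-7,9-dienoyl]cyclohex-2-en-1-one, via enol lactone 16 (not isolated), via acylpyridinium enolate 17 (not isolated)
Conditions: Et3N (2 equiv), DMAP (0.3 equiv), MeCN (0.01 M), rt to 45 °C; then 1 M HCl wash
Reagents that add atoms: none
Why: Proposed new method: the triethylammonium carboxylate of 15 should add to the ynone β-carbon C3 in a 6-exo-dig oxa-Michael closure to the enol δ-lactone 16, a vinylogous anhydride, which DMAP opens at the lactone carbonyl C1 to the tethered N-acylpyridinium β-diketone enolate 17; the enolate then attacks C1 through its central carbon C2 in a 6-exo-trig C-acylation that closes ring A, and deprotonation of the resulting β-triketone by Et3N makes the sequence irreversible. The closest known reaction types are the amine-catalysed addition of carboxylic acids to activated alkynes (enol esters as activated esters), the base-induced rearrangement of alkylidene lactones to cyclic 1,3-diones, and the DMAP- or cyanide-catalysed O-to-C acyl shift of 1,3-dione enol esters to 2-acyl-1,3-diones. No new stereocentre is formed; the C6 centre is carried over from 12 and is shielded from enolisation first as the carboxylate and afterwards as the triketonate. The step is stereoconvergent in that both the E and the Z enol lactone 16 open to the same enolate 17, and it needs C- over O-acylation and carboxylate over hydroxyl addition: the first is secured because only C-acylation gives the stabilised triketonate (O-acylation merely returns 16), the second by the TBS ether on the C6 oxygen, and oligomerisation is held back by high dilution.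

Step 9
Reactants: 18 (6R)-6-[(tert-butyldimethylsilyl)oxy]-3-hydroxy-2-[(7E,9E)-octadeca-7,9-dienoyl]cyclohex-2-en-1-one
Product: 19 (6R)-3,6-dihydroxy-2-[(7E,9E)-octadeca-7,9-dienoyl]cyclohex-2-en-1-one
Conditions: HF·pyridine, pyridine/THF, 0 °C to rt
Reagents that add atoms: none
Why: Desilylation with buffered HF avoids basic conditions, so the silyl ether should be cleaved without epimerising the α-hydroxy ketone centre, retro-Claisen cleavage of the β-triketone or isomerisation of the diene.

**Compound list**
1 | oct-7-ynoic acid | C#CCCCCCC(=O)O | starting material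
2 | 1-(oct-7-ynoyl)-1H-imidazole (formed in situ) | C#CCCCCCC(=O)n1ccnc1 | intermediate
3 | N-methoxy-N-methyloct-7-ynamide | C#CCCCCCC(=O)N(C)OC | intermediate
4 | (E)-N-methoxy-N-methyl-8-(4,4,5,5-tetramethyl-1,3,2-dioxaborolan-2-yl)oct-7-enamide | CON(C)C(=O)CCCCC/C=C/B1OC(C)(C)C(C)(C)O1 | intermediate
5 | dec-1-yne | CCCCCCCCC#C | starting material
6 | chlorobis(cyclopentadienyl)[(E)-dec-1-en-1-yl]zirconium (formed in situ) | CCCCCCCC/C=C/[Zr](Cl)(C1C=CC=C1)C1C=CC=C1 | intermediate
7 | (E)-1-iododec-1-ene | CCCCCCCC/C=C/I | intermediate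
8 | (7E,9E)-N-methoxy-N-methyloctadeca-7,9-dienamide | CCCCCCCC/C=C/C=C/CCCCCC(=O)N(C)OC | intermediate
9 | (R)-2-aminohex-5-ynoic acid (D-homopropargylglycine) | N[C@H](CCC#C)C(=O)O | starting material
10 | (R)-2-hydroxyhex-5-ynoic acid | O[C@H](CCC#C)C(=O)O | intermediate
11 | tert-butyldimethylsilyl (R)-2-[(tert-butyldimethylsilyl)oxy]hex-5-ynoate (formed in situ) | CC(C)(C)[Si](C)(C)O[C@H](CCC#C)C(=O)O[Si](C)(C)C(C)(C)C | intermediate
12 | (R)-2-[(tert-butyldimethylsilyl)oxy]hex-5-ynoic acid | CC(C)(C)[Si](C)(C)O[C@H](CCC#C)C(=O)O | intermediate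
13 | lithium (R)-2-[(tert-butyldimethylsilyl)oxy]-6-lithiohex-5-ynoate (formed in situ) | CC(C)(C)[Si](C)(C)O[C@H](CCC#C[Li])C(=O)O[Li] | intermediate
14 | dilithium salt of the tetrahedral adduct of 13 and 8, epimer mixture at the aminal carbon (formed in situ) | CCCCCCCC/C=C/C=C/CCCCCC(O[Li])(N(C)OC)C#CCC[C@@H](O[Si](C)(C)C(C)(C)C)C(=O)O[Li] | intermediate
15 | (2R,13E,15E)-2-[(tert-butyldimethylsilyl)oxy]-7-oxotetracosa-13,15-dien-5-ynoic acid | CCCCCCCC/C=C/C=C/CCCCCC(=O)C#CCC[C@@H](O[Si](C)(C)C(C)(C)C)C(=O)O | intermediate
16 | (3R)-3-[(tert-butyldimethylsilyl)oxy]-6-[(8E,10E)-2-oxononadeca-8,10-dien-1-ylidene]tetrahydro-2H-pyran-2-one, E/Z mixture at the exocyclic alkene (formed in situ) | CCCCCCCC/C=C/C=C/CCCCCC(=O)C=C1CC[C@@H](O[Si](C)(C)C(C)(C)C)C(=O)O1 | intermediate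
17 | 1-acyl-4-(dimethylamino)pyridinium zwitterion carrying the ring-opened β-diketone enolate (formed in situ) | CCCCCCCC/C=C/C=C/CCCCCC(=O)C=C([O-])CC[C@@H](O[Si](C)(C)C(C)(C)C)C(=O)[n+]1ccc(N(C)C)cc1 | intermediate
18 | (6R)-6-[(tert-butyldimethylsilyl)oxy]-3-hydroxy-2-[(7E,9E)-octadeca-7,9-dienoyl]cyclohex-2-en-1-one | CCCCCCCC/C=C/C=C/CCCCCC(=O)C1=C(O)CC[C@@H](O[Si](C)(C)C(C)(C)C)C1=O | intermediate
19 | (6R)-3,6-dihydroxy-2-[(7E,9E)-octadeca-7,9-dienoyl]cyclohex-2-en-1-one | CCCCCCCC/C=C/C=C/CCCCCC(=O)C1=C(O)CC[C@@H](O)C1=O | target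

**Step count and risks**

Total step count: 9. Longest linear sequence: 6 steps (steps 1, 2, 4, 7, 8, 9).

Steps most likely to fail:

1. Step 8 (proposed new method). The sequence may stall at the enol lactone, the acylpyridinium intermediate may lose configuration at C6 through ketene formation, intermolecular acyl transfer may give oligomers, or the ynone may isomerise to an allenone before lactonisation. The fallback uses known chemistry, sets out from 15 and comes back at 18. Conjugate addition of diethylamine (Et2NH, EtOH, rt) should give the enaminone acid F1, and mild hydrolysis (aq. oxalic acid, THF) the 5,7-dioxo acid F2. F2 is activated with CDI to the acyl imidazole F3, which is cyclised through its magnesium diketonate (MgCl2, Et3N, MeCN) in an intramolecular Claisen-type C-acylation that forms the same C1–C2 bond and gives 18.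

2. Step 7. The dilithium salt may aggregate and dissolve poorly, so that acyl transfer from the amide stays incomplete, or the amine released at the quench may add to the ynone. The fallback sets out from 8 and 11 (11 isolated by non-aqueous work-up instead of being hydrolysed) and comes back at 15. Reduction of 8 with i-Bu2AlH (THF, −78 °C) should give (7E,9E)-octadeca-7,9-dienal F4. The alkynylzinc reagent made from 11 with Et2Zn (toluene, N-methylimidazole) adds to F4 to give the propargylic alcohol silyl ester F5 (the carbinol configuration is immaterial). Oxidation with MnO2 (CH2Cl2) gives the ynone silyl ester F6, whose silyl ester is hydrolysed on work-up (AcOH/THF/H2O) to give 15.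

3. Step 2. The borane may coordinate to or reduce the N-methoxy-N-methylamide, and regiocontrol of the hydroboration may be incomplete. The fallback sets out from 3 and 7, bypasses 4 and step 4, and comes back at 8. Sonogashira coupling (Pd(PPh3)2Cl2, CuI, Et3N) should give the (E)-enyne amide F7. Trans-hydrosilylation of its triple bond with (EtO)3SiH and [Cp*Ru(MeCN)3]PF6 (CH2Cl2) gives the alkenylsilane F8 (the regioisomer mixture is immaterial). Protodesilylation with AgF (THF/MeOH/H2O) then gives the (7E,9E)-diene 8, a formal trans-semi-reduction of the enyne.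

Further compounds
F1 | step 8 | (2R,13E,15E)-2-[(tert-butyldimethylsilyl)oxy]-5-(diethylamino)-7-oxotetracosa-5,13,15-trienoic acid | CCCCCCCC/C=C/C=C/CCCCCC(=O)C=C(N(CC)CC)CC[C@@H](O[Si](C)(C)C(C)(C)C)C(=O)O
F2 | step 8 | (2R,13E,15E)-2-[(tert-butyldimethylsilyl)oxy]-5,7-dioxotetracosa-13,15-dienoic acid | CCCCCCCC/C=C/C=C/CCCCCC(=O)CC(=O)CC[C@@H](O[Si](C)(C)C(C)(C)C)C(=O)O
F3 | step 8 | 1-[(2R,13E,15E)-2-[(tert-butyldimethylsilyl)oxy]-5,7-dioxotetracosa-13,15-dienoyl]-1H-imidazole | CCCCCCCC/C=C/C=C/CCCCCC(=O)CC(=O)CC[C@@H](O[Si](C)(C)C(C)(C)C)C(=O)n1ccnc1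
F4 | step 7 | (7E,9E)-octadeca-7,9-dienal | CCCCCCCC/C=C/C=C/CCCCCC=O
F5 | step 7 | tert-butyldimethylsilyl (2R,13E,15E)-2-[(tert-butyldimethylsilyl)oxy]-7-hydroxytetracosa-13,15-dien-5-ynoate | CCCCCCCC/C=C/C=C/CCCCCC(O)C#CCC[C@@H](O[Si](C)(C)C(C)(C)C)C(=O)O[Si](C)(C)C(C)(C)C
F6 | step 7 | tert-butyldimethylsilyl (2R,13E,15E)-2-[(tert-butyldimethylsilyl)oxy]-7-oxotetracosa-13,15-dien-5-ynoate | CCCCCCCC/C=C/C=C/CCCCCC(=O)C#CCC[C@@H](O[Si](C)(C)C(C)(C)C)C(=O)O[Si](C)(C)C(C)(C)C
F7 | step 2 | (E)-N-methoxy-N-methyloctadec-9-en-7-ynamide | CCCCCCCC/C=C/C#CCCCCCC(=O)N(C)OC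
F8 | step 2 | (7Z,9E)-N-methoxy-N-methyl-8-(triethoxysilyl)octadeca-7,9-dienamide (with its 7-silyl regioisomer) | CCCCCCCC/C=C/C(=C/CCCCCC(=O)N(C)OC)[Si](OCC)(OCC)OCC
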